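Readings and results were generated by integration for an exercise; scatter was added.

The ratio of other capture product to target is the small quantity at the start of this flask, so we reckon it as a correction and then follow the rate of the target.

all flasks: substrate 0.050 M; gas 4.4 mM (held)

|  | first nucleophile | remark | time |
|---|---|---|---|
| spring | 0.028 M | run made earlier |  |
| dusk | 0.11 M | run made earlier |  |
| flask | 0.0550 M |  | 40 h |

| run | time / h | target / % | other capture product / % |
|---|---|---|---|
| spring | 2.00 | 8 | 4 |
| spring | 4.00 | 14 | 5 |
| spring | 6.00 | 13 | 8 |
| spring | 12.0 | 18 | 11 |
| spring | 25.0 | 13 | 12 |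
| dusk | 5.00 | 31 | 4 |
| dusk | 10.0 | 42 | 6 |
| dusk | 15.0 | 43 | 8 |
| dusk | 20.0 | 39 | 13 |
| dusk | 25.0 | 36 | 8 |

(readings scatter by 1.5 percentage points)

1. share of target in target plus other capture product at 15 min
2. share of target in target plus other capture product at 40 h
3. which of target and other capture product there is more of at 40 h

- the numbers in the tables scatter by 1.5 percentage points (one standard deviation)
- at the start none of the gas is in solution

The spring run reads a ratio of 0.500 at 2.00 h. No gas is in solution at the start, so we let the ratio grow in proportion to time and fall in proportion to the charge of first nucleophile. That gives 0.0318 in the flask at 15 min, a target share of 96.9 %.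

The target's net rate in the dusk run opens at 0.0620 h⁻¹ of the charge and drops to 0.0220 h⁻¹ over the next interval, 2.82 times slower. After 15.0 h the dusk readings fall, from 43 % to 36 % at 25.0 h. From 12.0 h to 25.0 h the spring target falls from 18 % to 13 %, which gives the fractional loss rate λ, the share of the target lost per hour 0.0250 h⁻¹, a pseudo-first-order constant read with the scatter of the readings.

Taking the reciprocal of the peak as linear in the reciprocal of the charge, we put the flask's peak at 29.2 %, near 12.0 h. The survival factor σ from then until 40 h is 0.496, which leaves 14.5 % of target. Against 10.0 % of other capture product, the mean of the spring and dusk readings at 25.0 h, that is a share of 59.1 %.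

The forecast gave 89 % at 15 min and 52 % at 40 h with target ahead, “so the lead is very uncertain”. Our shares stand higher.

The flask gives 97.4 % at 15 min and 61.2 % at 40 h, with target ahead at 17.1 % against 10.8 %.

    intermediate → solvolysis product (k = 10.6 h⁻¹)
    first nucleophile + intermediate → target (k = 156 L mol⁻¹ h⁻¹)
    substrate → intermediate (k = 0.181 h⁻¹)
    gas ⇌ second nucleophile, rate k4*(csat - [second nucleophile]) (kL = 0.327 h⁻¹)
    second nucleophile + target → over-reaction product (k = 6.70 L mol⁻¹ h⁻¹)
    second nucleophile + intermediate → other capture product (k = 1160 L mol⁻¹ h⁻¹)

With the step from second nucleophile and target to over-reaction product struck out, the share at 40 h is 74.8 %. Target plus over-reaction product in this flask comes to 35.7 %, and σ turns that into 17.7 %, against 17.1 % of target. In the neighbour flask with 0.22 M of first nucleophile the same sum is 70.9 %, and σ gives 35.2 %, against 37.3 % of target.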